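**Retrosynthetic overview**

1. Ring numbering: lactone O1, C2 (C=O), C3, C4, C5. The single ring is cut at C3–C4 (syn-aldol of an acyl enolate onto an aldehyde carbon) and at O1–C5 (acyl oxygen adding to C5); both bonds are made in one flask.
2. Enabling feature: carbinol C4 lies between enolisable C3 and fully substituted C5, and the C5 methyl is read as a masked exocyclic methylene. A C5=CH2 alkene allylic to the C4 hydroxyl lets the acyl oxygen close the oxolanone 5-exo at C5 under iodonium activation, with the C4 oxygen steering the alkene face.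
3. Precursors of the key step: imide 10 (its auxiliary carbon is the only purchased stereocentre) and the achiral 2-alkylacrolein 6. The auxiliary sets C3 and C4, C4 relays to C5, and the cyclisation expels the auxiliary.
4. 6 comes from pent-1-yne and 12-bromododecan-1-ol (acetylide alkylation, Na/NH3 reduction to the E-alkene, oxidation, α-methylenation). After the key step only C–I reduction (CH2I to the C5 methyl) and desilylation remain.
5. Ring order: the oxolan-2-one is the only ring and is closed in step 7.

Key step: step 7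

**Route**

Step 1
Reactants: 1 pent-1-yne; 2 12-bromododecan-1-ol
Product: 3 heptadec-13-yn-1-ol
Conditions: 1 (2.4 equiv), n-BuLi (2.3 equiv), THF/DMPU, −78 °C to rt
Reagents that add atoms: none
Why: Acetylide alkylation (SN2 of lithium pent-1-ynide on the primary bromide) should proceed with the hydroxyl carried as its lithium alkoxide, DMPU accelerating the substitution.

Step 2
Reactants: 3 heptadec-13-yn-1-ol
Product: 4 (13E)-heptadec-13-en-1-ol
Conditions: Na, NH3 (l), THF, −33 °C; then NH4Cl
Reagents that add atoms: none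
Why: Dissolving-metal reduction of the isolated dialkyl alkyne passes through the trans vinyl radical/anion and should give the E-alkene selectively.

Step 3
Reactants: 4 (13E)-heptadec-13-en-1-ol
Product: 5 (13E)-heptadec-13-enal
Conditions: TEMPO (cat.), PhI(OAc)2, CH2Cl2, rt
Reagents that add atoms: none
Why: Oxoammonium (TEMPO) oxidation of the primary alcohol should stop at the aldehyde and leave the isolated alkene untouched.

Step 4
Reactants: 5 (13E)-heptadec-13-enal
Product: 6 (13E)-2-methylideneheptadec-13-enal
Conditions: 37% aq. formaldehyde, pyrrolidine (cat.), propionic acid (cat.), i-PrOH, 45 °C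
Reagents that add atoms: formaldehyde, C=O
Why: Organocatalytic α-methylenation (Mannich condensation through the enamine, then β-elimination of the amine) should give the 2-substituted acrolein.

Step 5
Reactants: 7 3-[(tert-butyldimethylsilyl)oxy]propan-1-ol
Product: 8 3-[(tert-butyldimethylsilyl)oxy]propanoic acid
Conditions: TEMPO (cat.), PhI(OAc)2 (2.2 equiv), MeCN/H2O, rt
Reagents that add atoms: water, O
Why: TEMPO/PhI(OAc)2 oxidation in aqueous MeCN should take the primary alcohol through the aldehyde hydrate to the acid, the TBS ether tolerating the weakly acidic medium.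

Step 6
Reactants: 8 3-[(tert-butyldimethylsilyl)oxy]propanoic acid; 9 (4S)-4-benzyl-1,3-oxazolidin-2-one
Product: 10 (4S)-4-benzyl-3-{3-[(tert-butyldimethylsilyl)oxy]propanoyl}-1,3-oxazolidin-2-one
Conditions: PivCl, Et3N, THF, −20 °C; then 9, LiCl, rt
Reagents that add atoms: none
Why: N-Acylation of the oxazolidinone through the mixed pivalic anhydride should give the Evans imide without touching the stereocentre.

Step 7
Reactants: 10 (4S)-4-benzyl-3-{3-[(tert-butyldimethylsilyl)oxy]propanoyl}-1,3-oxazolidin-2-one; 6 (13E)-2-methylideneheptadec-13-enal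
Product: 15 (3S,4S,5R)-3-{[(tert-butyldimethylsilyl)oxy]methyl}-4-hydroxy-5-(iodomethyl)-5-[(11E)-pentadec-11-en-1-yl]oxolan-2-one, via boron enolate 11 (not isolated), via boron aldolate 12 (not isolated), via syn-aldol imide 13 (not isolated), via iminium ether iodide 14 (not isolated)
Conditions: Bu2BOTf, i-Pr2NEt, CH2Cl2, 0 °C; 6, −78 to 0 °C; then pH 7 phosphate buffer, MeOH/THF, 0 °C; then I2, NaHCO3, 0 °C, dark; Na2S2O3 work-up
Reagents that add atoms: iodine, II; water, O
Why: The Z-boron enolate 11 should add to 6 through a chair Zimmerman–Traxler transition state to give syn-aldolate 12 (C3–C4 bond); after the buffer frees alcohol 13, I2 forms an iodonium ion on the C5=CH2 alkene that the imide acyl oxygen opens at tertiary C5 (O1–C5 bond), and water hydrolyses iminium ether 14 to the lactone carbonyl with release of auxiliary 9. The closest known reaction types are the Evans syn-aldol with 2-substituted acroleins and the iodolactonisation of γ,δ-unsaturated N-acyloxazolidinones and of 3-hydroxypent-4-enamides. The lactone closes 5-exo-trig with Markovnikov regiochemistry and anti addition of oxygen and iodine. C3 and C4 are set by the (S)-benzyl auxiliary, which shields one enolate face in the dipole-minimised chair; C5 is set by C4 through 1,2-induction, the alkene reacting through the conformer with the allylic C4–O bond in the alkene plane (hydroxyl-in-plane conformer, the most nucleophilic one because the C–O bond then lies orthogonal to the π system) and iodine arriving anti to C3, so that CH2I should end cis to the hydroxyl. The step needs chemoselectivity for the allylic 1,1-disubstituted alkene over the remote E-alkene, which the internal acyl-oxygen nucleophile and the reversibility of iodine addition to isolated alkenes should secure, and for acyl oxygen over silyl ether oxygen, which the bulky, weakly basic TBS ether should secure.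

Step 8
Reactants: 15 (3S,4S,5R)-3-{[(tert-butyldimethylsilyl)oxy]methyl}-4-hydroxy-5-(iodomethyl)-5-[(11E)-pentadec-11-en-1-yl]oxolan-2-one
Product: 16 (3S,4S,5R)-3-{[(tert-butyldimethylsilyl)oxy]methyl}-4-hydroxy-5-methyl-5-[(11E)-pentadec-11-en-1-yl]oxolan-2-one
Conditions: Bu3SnH (1.2 equiv), Et3B (cat.), air, toluene, 0 °C to rt
Reagents that add atoms: none
Why: Radical-chain dehalogenation should turn CH2I into the C5 methyl, since iodine abstraction by the stannyl radical and hydrogen transfer to the primary radical outrun both 1,2-acyloxy shift and reversible stannyl addition to the remote alkene, so no stereocentre or alkene geometry should change.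

Step 9
Reactants: 16 (3S,4S,5R)-3-{[(tert-butyldimethylsilyl)oxy]methyl}-4-hydroxy-5-methyl-5-[(11E)-pentadec-11-en-1-yl]oxolan-2-one
Product: 17 (3S,4S,5R)-4-hydroxy-3-(hydroxymethyl)-5-methyl-5-[(11E)-pentadec-11-en-1-yl]oxolan-2-one
Conditions: HF·pyridine, pyridine/THF, 0 °C to rt
Reagents that add atoms: none
Why: Fluoride cleavage of the primary TBS ether under buffered, mildly acidic conditions should free the hydroxymethyl group without retro-aldol, elimination or C3 epimerisation of the β-hydroxy lactone.

**Compound list**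

1 | pent-1-yne | CCCC#C | starting material
2 | 12-bromododecan-1-ol | OCCCCCCCCCCCCBr | starting material
3 | heptadec-13-yn-1-ol | CCCC#CCCCCCCCCCCCCO | intermediate
4 | (13E)-heptadec-13-en-1-ol | CCC/C=C/CCCCCCCCCCCCO | intermediate
5 | (13E)-heptadec-13-enal | CCC/C=C/CCCCCCCCCCCC=O | intermediate
6 | (13E)-2-methylideneheptadec-13-enal | CCC/C=C/CCCCCCCCCCC(=C)C=O | intermediate
7 | 3-[(tert-butyldimethylsilyl)oxy]propan-1-ol | CC(C)(C)[Si](C)(C)OCCCO | starting material
8 | 3-[(tert-butyldimethylsilyl)oxy]propanoic acid | CC(C)(C)[Si](C)(C)OCCC(=O)O | intermediate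
9 | (4S)-4-benzyl-1,3-oxazolidin-2-one | O=C1N[C@@H](Cc2ccccc2)CO1 | starting material
10 | (4S)-4-benzyl-3-{3-[(tert-butyldimethylsilyl)oxy]propanoyl}-1,3-oxazolidin-2-one | CC(C)(C)[Si](C)(C)OCCC(=O)N1[C@@H](Cc2ccccc2)COC1=O | intermediate
11 | (4S)-4-benzyl-3-[(1Z)-3-[(tert-butyldimethylsilyl)oxy]-1-[(dibutylboranyl)oxy]prop-1-en-1-yl]-1,3-oxazolidin-2-one (boron enolate) | CCCCB(CCCC)O/C(=C\CO[Si](C)(C)C(C)(C)C)N1[C@@H](Cc2ccccc2)COC1=O | intermediate
12 | (4S)-4-benzyl-3-[(2S,3S,15E)-2-{[(tert-butyldimethylsilyl)oxy]methyl}-3-[(dibutylboranyl)oxy]-4-methylidenenonadec-15-enoyl]-1,3-oxazolidin-2-one (boron aldolate) | CCC/C=C/CCCCCCCCCCC(=C)[C@@H](OB(CCCC)CCCC)[C@H](CO[Si](C)(C)C(C)(C)C)C(=O)N1[C@@H](Cc2ccccc2)COC1=O | intermediate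
13 | (4S)-4-benzyl-3-[(2S,3S,15E)-2-{[(tert-butyldimethylsilyl)oxy]methyl}-3-hydroxy-4-methylidenenonadec-15-enoyl]-1,3-oxazolidin-2-one (syn-aldol imide) | CCC/C=C/CCCCCCCCCCC(=C)[C@@H](O)[C@H](CO[Si](C)(C)C(C)(C)C)C(=O)N1[C@@H](Cc2ccccc2)COC1=O | intermediate
14 | (4S)-4-benzyl-3-[(3S,4S,5R)-3-{[(tert-butyldimethylsilyl)oxy]methyl}-4-hydroxy-5-(iodomethyl)-5-[(11E)-pentadec-11-en-1-yl]oxolan-2-ylidene]-2-oxo-1,3-oxazolidin-3-ium iodide (iminium ether iodide) | CCC/C=C/CCCCCCCCCC[C@@]1(CI)OC(=[N+]2[C@@H](Cc3ccccc3)COC2=O)[C@@H](CO[Si](C)(C)C(C)(C)C)[C@@H]1O.[I-] | intermediate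
15 | (3S,4S,5R)-3-{[(tert-butyldimethylsilyl)oxy]methyl}-4-hydroxy-5-(iodomethyl)-5-[(11E)-pentadec-11-en-1-yl]oxolan-2-one | CCC/C=C/CCCCCCCCCC[C@@]1(CI)OC(=O)[C@@H](CO[Si](C)(C)C(C)(C)C)[C@@H]1O | intermediate
16 | (3S,4S,5R)-3-{[(tert-butyldimethylsilyl)oxy]methyl}-4-hydroxy-5-methyl-5-[(11E)-pentadec-11-en-1-yl]oxolan-2-one | CCC/C=C/CCCCCCCCCC[C@@]1(C)OC(=O)[C@@H](CO[Si](C)(C)C(C)(C)C)[C@@H]1O | intermediate
17 | (3S,4S,5R)-4-hydroxy-3-(hydroxymethyl)-5-methyl-5-[(11E)-pentadec-11-en-1-yl]oxolan-2-one | CCC/C=C/CCCCCCCCCC[C@@]1(C)OC(=O)[C@@H](CO)[C@@H]1O | target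

**Step count and risks**

Total steps: 9. Longest linear sequence: 7 (steps 1, 2, 3, 4, 7, 8, 9); steps 5 and 6 form the side branch.

Steps most likely to fail:

Step 7 (key). The iodocyclisation may proceed with poor facial selectivity at C5, or the silyl ether oxygen may compete with the acyl oxygen for the iodonium ion. Fallback (sets out from 6, returns at 15): the C5 configuration is installed by a catalytic epoxidation ahead of the aldol and then carried over stereospecifically instead of being induced in the cyclisation. Amine-catalysed asymmetric epoxidation of the α-branched enal 6 (aqueous H2O2, 9-amino-9-deoxy-epi-cinchona alkaloid salt, the pseudo-enantiomer that leads to the R epoxide) should give (2R)-2-[(11E)-pentadec-11-en-1-yl]oxirane-2-carbaldehyde F1. Evans syn-aldol of 10 with F1 (Bu2BOTf, i-Pr2NEt, buffered work-up, isolated) should give the epoxy aldol imide F2. Camphorsulfonic acid in wet CH2Cl2 should make the acyl oxygen open the epoxide at its fully substituted carbon with inversion (5-exo), water releasing 9 and giving the 5-(hydroxymethyl) lactone F3. Iodination of the primary hydroxyl under Appel-type conditions (I2, PPh3, imidazole, toluene), the primary alcohol reacting ahead of the hindered secondary one, then leads to 15.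

Step 4. Self-condensation of the aldehyde or oligomerisation of the 2-alkylacrolein under the amine/acid catalysis may erode material. Fallback (sets out from 5, returns at 6): a stepwise, stoichiometric Mannich route with isolated intermediates. Eschenmoser's salt and Et3N in CH2Cl2 should give the Mannich base (13E)-2-[(dimethylamino)methyl]heptadec-13-enal F4. Quaternisation with MeI should give the ammonium iodide (13E)-2-formyl-N,N,N-trimethylheptadec-13-en-1-aminium iodide F5. Elimination with NaHCO3 in a two-phase mixture at rt should release 6, which is taken directly into step 7.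

Step 1. The alkylation may stall because the lithium alkoxide aggregates the acetylide, or loss of HBr may compete. Fallback (sets out from 2, returns at 3): a protecting-group route. 3,4-Dihydro-2H-pyran with pyridinium p-toluenesulfonate should give 2-[(12-bromododecyl)oxy]oxane F6. Alkylation of lithium pent-1-ynide (n-BuLi, THF/DMPU) should give 2-(heptadec-13-yn-1-yloxy)oxane F7. Acetal exchange (pyridinium p-toluenesulfonate, MeOH) should return 3.

**Further compounds**

F1 | step 7 | (2R)-2-[(11E)-pentadec-11-en-1-yl]oxirane-2-carbaldehyde | CCC/C=C/CCCCCCCCCC[C@@]1(CO1)C=O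
F2 | step 7 | (4S)-4-benzyl-3-[(2S,3S)-2-{[(tert-butyldimethylsilyl)oxy]methyl}-3-hydroxy-3-{(2R)-2-[(11E)-pentadec-11-en-1-yl]oxiran-2-yl}propanoyl]-1,3-oxazolidin-2-one | CCC/C=C/CCCCCCCCCC[C@@]1(CO1)[C@@H](O)[C@H](CO[Si](C)(C)C(C)(C)C)C(=O)N2[C@@H](Cc3ccccc3)COC2=O
F3 | step 7 | (3S,4S,5S)-3-{[(tert-butyldimethylsilyl)oxy]methyl}-4-hydroxy-5-(hydroxymethyl)-5-[(11E)-pentadec-11-en-1-yl]oxolan-2-one | CCC/C=C/CCCCCCCCCC[C@@]1(CO)OC(=O)[C@@H](CO[Si](C)(C)C(C)(C)C)[C@@H]1O
F4 | step 4 | (13E)-2-[(dimethylamino)methyl]heptadec-13-enal | CCC/C=C/CCCCCCCCCCC(CN(C)C)C=O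
F5 | step 4 | (13E)-2-formyl-N,N,N-trimethylheptadec-13-en-1-aminium iodide | CCC/C=C/CCCCCCCCCCC(C[N+](C)(C)C)C=O.[I-]
F6 | step 1 | 2-[(12-bromododecyl)oxy]oxane | BrCCCCCCCCCCCCOC1CCCCO1
F7 | step 1 | 2-(heptadec-13-yn-1-yloxy)oxane | CCCC#CCCCCCCCCCCCCOC1CCCCO1
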